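Assumption: natural (2E,7R,11R)-phytol of chlorophyll origin (≥95 % E) and menadiol diacetate (vitamin K4) are bought as such; a few per cent of Z isomer, from the phytol or from step 3, is removed at the end by chromatography.

**Retrosynthetic overview**
1. Phylloquinone ⇐ deacetylation and oxidation of 3-phytyl-menadiol 1-acetate. No ring is built: both rings of the naphthalene come intact from menadiol diacetate.
2. The ring C3–side-chain C1' bond ⇐ intramolecular [1,3] O-to-C shift of an aryl phytyl ether whose oxygen sits at C4, next to the only free ring position.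
3. Key disconnection: the aryl–O–CH2 ether bond ⇐ Mitsunobu coupling of menadiol 1-monoacetate with natural phytol, which supplies the E olefin and both stereocentres.
4. Menadiol 1-monoacetate ⇐ selective removal of the unhindered 4-acetyl group of menadiol diacetate.

**Route**

Step 1
Reactants: 1 menadiol diacetate (2-methylnaphthalene-1,4-diyl diacetate)
Product: 2 4-hydroxy-2-methylnaphthalen-1-yl acetate (menadiol 1-monoacetate)
Conditions: n-BuNH2 (1.05 equiv), THF, 0 °C → rt, N2; dilute HCl wash, crystallise
Reagents that add atoms: none
Why: Chemoselective aminolysis of an aryl ester: the 4-acetate is flanked only by hydrogens and is cleaved, while the 1-acetate is shielded by the ortho methyl group and the peri hydrogen and survives; no stereocentre is involved.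

Step 2
Reactants: 2 4-hydroxy-2-methylnaphthalen-1-yl acetate; 3 natural phytol, (2E,7R,11R)-3,7,11,15-tetramethylhexadec-2-en-1-ol
Product: 4 2-methyl-4-{[(2E,7R,11R)-3,7,11,15-tetramethylhexadec-2-en-1-yl]oxy}naphthalen-1-yl acetate
Conditions: PPh3 (1.3 equiv), DIAD (1.3 equiv), THF, 0 °C → rt, N2, dark; hexane trituration to remove by-products
Reagents that add atoms: none
Why: Mitsunobu etherification, in which the naphthol (pKa about 10) displaces the alkoxyphosphonium group by SN2 at the primary allylic carbon under neutral conditions, so the aryl acetate, the E double bond and the remote 7R and 11R centres are untouched.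

Step 3
Reactants: 4 2-methyl-4-{[(2E,7R,11R)-3,7,11,15-tetramethylhexadec-2-en-1-yl]oxy}naphthalen-1-yl acetate
Product: 5 4-hydroxy-2-methyl-3-[(2E,7R,11R)-3,7,11,15-tetramethylhexadec-2-en-1-yl]naphthalen-1-yl acetate
Conditions: Li[B(C6F5)4]·2.5Et2O (10 mol %), 2,6-di-tert-butyl-4-methylpyridine (5 mol %), CH2Cl2 (0.05 M), −20 → 20 °C, Ar
Reagents that add atoms: none
Why: Proposed new method: a lithium-cation-catalysed contact-ion-pair [1,3] O-to-C allyl shift, in which the weakly coordinated Li+ binds the ether oxygen and ionises the C–O bond to a lithium naphtholate/E-phytyl cation pair; the inert borate anion cannot add reversibly at the tertiary allyl carbon (the usual route to E/Z leakage) and the cation keeps its geometry through its rotation barrier; ring carbon C3, the only free ortho position (para is blocked by the acetate), then captures the primary allyl terminus and a proton shift restores the naphthol, so no strong Brønsted acid forms and the hindered pyridine mops up traces that would cyclise the product to a chromane; the closest known reaction types are the BF3- or clay-promoted [1,3] shifts of aryl prenyl ethers and the [1,3] shifts of allyl vinyl ethers in concentrated LiClO4–Et2O; no stereocentre is formed and 7R and 11R are untouched.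

Step 4
Reactants: 5 4-hydroxy-2-methyl-3-[(2E,7R,11R)-3,7,11,15-tetramethylhexadec-2-en-1-yl]naphthalen-1-yl acetate
Product: 7 phylloquinone, via phyllohydroquinone 6 (not isolated)
Conditions: NaOMe (2 equiv), degassed MeOH–THF, Ar, 0 °C → rt; AcOH (2.1 equiv), extract into Et2O under Ar; then Ag2O (2 equiv), MgSO4, Et2O, rt, dark
Reagents that add atoms: none
Why: Methoxide transesterification of the aryl acetate followed by the classical Ag2O oxidation of a hydroquinone to its quinone; acidifying before the oxidation keeps the base-labile quinone away from alkoxide, and neither operation touches the E olefin or the 7R and 11R centres.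

**Compound list**
1 | menadiol diacetate (vitamin K4; 2-methylnaphthalene-1,4-diyl diacetate) | CC(=O)Oc1c(C)cc(OC(C)=O)c2ccccc12 | starting material
2 | 4-hydroxy-2-methylnaphthalen-1-yl acetate (menadiol 1-monoacetate) | CC(=O)Oc1c(C)cc(O)c2ccccc12 | intermediate
3 | natural phytol, (2E,7R,11R)-3,7,11,15-tetramethylhexadec-2-en-1-ol | OC/C=C(\C)CCC[C@H](C)CCC[C@H](C)CCCC(C)C | starting material
4 | 2-methyl-4-{[(2E,7R,11R)-3,7,11,15-tetramethylhexadec-2-en-1-yl]oxy}naphthalen-1-yl acetate | CC(=O)Oc1c(C)cc(OC/C=C(\C)CCC[C@H](C)CCC[C@H](C)CCCC(C)C)c2ccccc12 | intermediate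
5 | 4-hydroxy-2-methyl-3-[(2E,7R,11R)-3,7,11,15-tetramethylhexadec-2-en-1-yl]naphthalen-1-yl acetate | CC(=O)Oc1c(C)c(C/C=C(\C)CCC[C@H](C)CCC[C@H](C)CCCC(C)C)c(O)c2ccccc12 | intermediate
6 | phyllohydroquinone, 2-methyl-3-[(2E,7R,11R)-3,7,11,15-tetramethylhexadec-2-en-1-yl]naphthalene-1,4-diol | Cc1c(C/C=C(\C)CCC[C@H](C)CCC[C@H](C)CCCC(C)C)c(O)c2ccccc2c1O | intermediate
7 | phylloquinone, 2-methyl-3-[(2E,7R,11R)-3,7,11,15-tetramethylhexadec-2-en-1-yl]naphthalene-1,4-dione | CC1=C(C/C=C(\C)CCC[C@H](C)CCC[C@H](C)CCCC(C)C)C(=O)c2ccccc2C1=O | target

**Step count**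
Total steps: 4. Longest linear sequence: 4 steps (1 → 2 → 4 → 5 → 7); phytol 3 enters unchanged in step 2.

**Steps most likely to fail**

Step 3 (the proposed new shift). The lithium salt may not ionise the ether, or the ion pair may lose E geometry or eliminate to phytadienes. The fallback is known chemistry and sets out from 2 and 3, bypassing ether 4: the classical BF3·OEt2-catalysed Friedel–Crafts condensation of menadiol 1-monoacetate with phytol in dioxane at 50 °C alkylates C3 directly. Excess 2 is recovered by base extraction. It comes back to the route at 5 and makes no new compound (F0).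

Step 1 (regioselectivity of the mono-deacetylation). Aminolysis may also touch the 1-acetate or stop short. The fallback sets out from 1. Complete methanolysis (K2CO3, degassed MeOH, Ar) gives menadiol F1. TBSCl and imidazole in DMF at −20 °C silylate the less hindered 4-hydroxyl to give 4-[(tert-butyldimethylsilyl)oxy]-2-methylnaphthalen-1-ol F2. Ac2O, Et3N and DMAP give 4-[(tert-butyldimethylsilyl)oxy]-2-methylnaphthalen-1-yl acetate F3. TBAF buffered with AcOH in THF at 0 °C removes the silyl group, and the sequence comes back to the route at 2.

Step 2 (Mitsunobu etherification). The ambident naphthol may give some C-alkylation or SN2' product, and the hydroquinone monoester may oxidise. The fallback sets out from 3. PBr3 with a trace of pyridine in hexane–Et2O at −10 °C gives (2E,7R,11R)-1-bromo-3,7,11,15-tetramethylhexadec-2-ene (phytyl bromide) F4. Williamson O-alkylation of 2 with F4 and Cs2CO3 in DMF at 0 °C under N2 comes back to the route at 4.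

**Further compounds**
F0 | step 3 | none | none
F1 | step 1 | menadiol, 2-methylnaphthalene-1,4-diol | Cc1cc(O)c2ccccc2c1O
F2 | step 1 | 4-[(tert-butyldimethylsilyl)oxy]-2-methylnaphthalen-1-ol | Cc1cc(O[Si](C)(C)C(C)(C)C)c2ccccc2c1O
F3 | step 1 | 4-[(tert-butyldimethylsilyl)oxy]-2-methylnaphthalen-1-yl acetate | CC(=O)Oc1c(C)cc(O[Si](C)(C)C(C)(C)C)c2ccccc12
F4 | step 2 | (2E,7R,11R)-1-bromo-3,7,11,15-tetramethylhexadec-2-ene (phytyl bromide) | BrC/C=C(\C)CCC[C@H](C)CCC[C@H](C)CCCC(C)C
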